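The resorcinol ring is disconnected at its C1–C6 bond. Its substitution (acyl at C1, OH at C2 and C4, 4-methylpentyl at C3, H at C5 and C6) is the alternating pattern of a folded poly-β-carbonyl chain. C2 and C4 are therefore carried as chain ketones and C6 as a masked aldehyde. In one operation the key step unmasks that aldehyde, closes the carbocycle by intramolecular aldol condensation and aromatises it to the target, with no protecting group left to remove. Its precursor is an acyclic 1,3,5-triketone with the intact 4,5-dichloropyrrole at one end, the 4-methylpentyl group on the central carbon and a dimethyl acetal at the other end.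

Key step: step 5

Remark: the target has no stereocentre, so it is achiral and no enantiomer has to be selected. The CH groups between two carbonyls in 6, 7, 10, 11 and 12 are enolisable; these compounds are handled as stereoisomer mixtures and the centres vanish on aromatisation.
Remark on numbering: in 8, 10 and 11 the chain is numbered from the pyrrolyl ketone carbon (C1) to the acetal or aldehyde carbon (C7). Ring C1–C6 of 13 derive from chain C2–C7.

Step 1
Reactants: 1 tert-butyl 3-oxobutanoate (tert-butyl acetoacetate); 2 1-bromo-4-methylpentane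
Product: 3 tert-butyl 8-methyl-3-oxononanoate
Conditions: NaH (1.1 equiv), THF, 0 °C; n-BuLi (1.05 equiv), 0 °C; then 2, 0 °C → rt; cold dilute HCl work-up
Reagents that add atoms: none
Why: Huckin–Weiler dianion alkylation, in which the terminal carbanion of the acetoacetate dianion is far more nucleophilic than the stabilised central carbon, so the primary bromide should be displaced (SN2) only at the γ-carbon while the bulky tert-butyl ester resists attack by n-BuLi.

Step 2
Reactants: 4 4,5-dichloro-1H-pyrrole-2-carboxylic acid; 3 tert-butyl 8-methyl-3-oxononanoate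
Product: 6 tert-butyl 2-(4,5-dichloro-1H-pyrrole-2-carbonyl)-8-methyl-3-oxononanoate, via acid chloride 5 (not isolated)
Conditions: (COCl)2 (1.3 equiv), cat. DMF, CH2Cl2, 0 °C → rt, concentrate; then 3, MgCl2 (1.1 equiv), pyridine (2.2 equiv), CH2Cl2, 0 °C → rt; cold 1 M HCl work-up
Reagents that add atoms: none
Why: Acid chloride formation followed by Rathke-type MgCl2/amine C-acylation of a β-keto ester, in which the chelated magnesium enolate reacts at carbon and pyridine is too weak a base to deprotonate the pyrrole N–H, so the acid chloride should not condense with itself; the new CH centre is enolised and needs no control.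

Step 3
Reactants: 6 tert-butyl 2-(4,5-dichloro-1H-pyrrole-2-carbonyl)-8-methyl-3-oxononanoate
Product: 8 1-(4,5-dichloro-1H-pyrrol-2-yl)-8-methylnonane-1,3-dione, via keto acid 7 (not isolated)
Conditions: TFA–CH2Cl2 (1:3), rt; then toluene, 80 °C
Reagents that add atoms: none
Why: Acidolysis of the tert-butyl ester (loss of isobutene) gives a β-keto acid flanked by two ketones, which should decarboxylate on gentle warming through the usual cyclic transition state and leave the unsymmetrical 1,3-diketone without regiochemical ambiguity.

Step 4
Reactants: 8 1-(4,5-dichloro-1H-pyrrol-2-yl)-8-methylnonane-1,3-dione; 9 methyl 3,3-dimethoxypropanoate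
Product: 10 1-(4,5-dichloro-1H-pyrrol-2-yl)-7,7-dimethoxy-4-(4-methylpentyl)heptane-1,3,5-trione
Conditions: LDA (4.2 equiv), THF, −78 → 0 °C; then 9 (1.2 equiv), −78 → −20 °C; AcOH, −78 °C; pH 6 phosphate work-up
Reagents that add atoms: none
Why: Hauser–Harris γ-acylation of a β-diketone polyanion (Claisen type), in which LDA removes N–H, a C2–H and then a C4–H, and C4, the only unstabilised carbanion of the trianion, should add to the ester carbonyl of 9 while the extra equivalent of base takes up the acidic proton of the new triketone, the N-anion shields the pyrrolyl ketone and the acetal is inert to base; the new C4 centre is enolisable and is not controlled.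

Step 5
Reactants: 10 1-(4,5-dichloro-1H-pyrrol-2-yl)-7,7-dimethoxy-4-(4-methylpentyl)heptane-1,3,5-trione
Product: 13 (4,5-dichloro-1H-pyrrol-2-yl)[2,4-dihydroxy-3-(4-methylpentyl)phenyl]methanone, via trioxoheptanal 11 (not isolated), via cyclic aldol 12 (not isolated)
Conditions: 1 M HCl–THF (1:4), rt, dilute; then excess 2 M aq KOH, MeOH, Ar, 0 °C → rt; 1 M HCl to pH 3
Reagents that add atoms: none
Why: Dilute acid hydrolyses the dimethyl acetal of 10 to aldehyde 11, and in the basic stage the enolate of the most acidic carbon, chain C2 between the pyrrolyl ketone and the C3 ketone, adds to the C7 formyl group to form the C2–C7 bond (ring C1–C6) in aldol 12, which loses water by E1cB and reaches the resorcinol by two keto–enol tautomerisations. The closest known reaction type is the base-mediated aldol cyclisation and aromatisation of poly-β-carbonyl chains (Collie–Harris polyketone chemistry), together with the classical condensation of β-keto aldehydes to benzenes. The six-membered carbocycle closes in the 6-(enolendo)-exo-trig mode. No stereocentre remains, since the transient centres of 12 are erased by dehydration and enolisation. The step needs closure through carbon instead of oxygen, and this aldol in preference to attack of C6 on the C1 ketone or hydroxide cleavage of the chain: the formyl carbon is the most electrophilic and least hindered carbonyl, the C1 ketone is deactivated as part of the pyrrolide (a vinylogous amide anion), and C4 could reach C7 only through a four-membered ring. Any 4-pyranone formed by O-closure in the acid stage should be reopened by hydroxide at its unsubstituted ring carbon, and the irreversible aromatisation should drain these equilibria to 13.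

Compound list
1 | tert-butyl 3-oxobutanoate (tert-butyl acetoacetate) | CC(=O)CC(=O)OC(C)(C)C | starting material
2 | 1-bromo-4-methylpentane | CC(C)CCCBr | starting material
3 | tert-butyl 8-methyl-3-oxononanoate | CC(C)CCCCC(=O)CC(=O)OC(C)(C)C | intermediate
4 | 4,5-dichloro-1H-pyrrole-2-carboxylic acid | OC(=O)c1cc(Cl)c(Cl)[nH]1 | starting material
5 | 4,5-dichloro-1H-pyrrole-2-carbonyl chloride (not isolated) | O=C(Cl)c1cc(Cl)c(Cl)[nH]1 | intermediate
6 | tert-butyl 2-(4,5-dichloro-1H-pyrrole-2-carbonyl)-8-methyl-3-oxononanoate (racemic, enolised) | CC(C)CCCCC(=O)C(C(=O)OC(C)(C)C)C(=O)c1cc(Cl)c(Cl)[nH]1 | intermediate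
7 | 2-(4,5-dichloro-1H-pyrrole-2-carbonyl)-8-methyl-3-oxononanoic acid (not isolated) | CC(C)CCCCC(=O)C(C(=O)O)C(=O)c1cc(Cl)c(Cl)[nH]1 | intermediate
8 | 1-(4,5-dichloro-1H-pyrrol-2-yl)-8-methylnonane-1,3-dione | CC(C)CCCCC(=O)CC(=O)c1cc(Cl)c(Cl)[nH]1 | intermediate
9 | methyl 3,3-dimethoxypropanoate | COC(CC(=O)OC)OC | starting material
10 | 1-(4,5-dichloro-1H-pyrrol-2-yl)-7,7-dimethoxy-4-(4-methylpentyl)heptane-1,3,5-trione (key-step precursor, racemic, enolised) | COC(OC)CC(=O)C(CCCC(C)C)C(=O)CC(=O)c1cc(Cl)c(Cl)[nH]1 | intermediate
11 | 7-(4,5-dichloro-1H-pyrrol-2-yl)-4-(4-methylpentyl)-3,5,7-trioxoheptanal (not isolated) | O=CCC(=O)C(CCCC(C)C)C(=O)CC(=O)c1cc(Cl)c(Cl)[nH]1 | intermediate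
12 | 4-(4,5-dichloro-1H-pyrrole-2-carbonyl)-5-hydroxy-2-(4-methylpentyl)cyclohexane-1,3-dione (not isolated, stereoisomer mixture) | O=C1CC(O)C(C(=O)c2cc(Cl)c(Cl)[nH]2)C(=O)C1CCCC(C)C | intermediate
13 | (4,5-dichloro-1H-pyrrol-2-yl)[2,4-dihydroxy-3-(4-methylpentyl)phenyl]methanone | CC(C)CCCc1c(O)ccc(C(=O)c2cc(Cl)c(Cl)[nH]2)c1O | target

Total step count: 5
Longest linear sequence: 5 steps (1 → 3 → 6 → 8 → 10 → 13); acid 4 enters at step 2 and ester 9 at step 4.

Steps most likely to fail

Step 5 (key step). The chain may close through oxygen in the acid stage to a pyranone that does not reopen. Hydroxide may cleave the chain by retro-Claisen attack. The aldol may also run in the opposite sense, onto the pyrrolyl ketone. The fallback gives up the ring construction and builds the ketone on a preformed arene; it sets out from acid chloride 5 (made from 4 as in step 2) and bromide 2 and returns at 13. Commercial 1,3-dimethoxybenzene is lithiated between the two methoxy groups (n-BuLi, THF, 0 °C → rt) and alkylated with 2 to give 1,3-dimethoxy-2-(4-methylpentyl)benzene F1. Friedel–Crafts acylation of F1 with 5 (AlCl3, CH2Cl2, 0 °C) at C4, the only position activated by both methoxy groups, should give (4,5-dichloro-1H-pyrrol-2-yl)[2,4-dimethoxy-3-(4-methylpentyl)phenyl]methanone F2. BBr3 (CH2Cl2, −78 °C → rt) then cleaves both methyl ethers to 13.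

Step 4. The enolisable acetal ester may transfer a proton to the polyanion (with β-elimination of methoxide) instead of being attacked at its carbonyl, or trianion formation may be incomplete. The fallback replaces the Claisen acylation by aldol addition and oxidation; it sets out from diketone 8 and ester 9 and returns at 10. Ester 9 is reduced with DIBAL-H (CH2Cl2, −78 °C) to 3,3-dimethoxypropanal F3. The trianion of 8 (LDA, 3.2 equiv, THF, −78 °C) adds to F3, since an aldehyde is attacked much faster than it is deprotonated, and should give 1-(4,5-dichloro-1H-pyrrol-2-yl)-5-hydroxy-7,7-dimethoxy-4-(4-methylpentyl)heptane-1,3-dione F4 as a diastereomer mixture. Dess–Martin periodinane (NaHCO3, CH2Cl2, 0 °C → rt) oxidises the carbinol to 10.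

Step 2. The N–H acid chloride may condense with itself through nitrogen, or the magnesium enolate may be acylated on oxygen instead of carbon. The fallback reverses the polarity so that the pyrrole fragment is the nucleophile; it sets out from acid 4, returns at diketone 8, and makes steps 1 and 3 unnecessary. Acid 4 is coupled with N,O-dimethylhydroxylamine hydrochloride (CDI, THF, rt) to 4,5-dichloro-N-methoxy-N-methyl-1H-pyrrole-2-carboxamide F5. Excess MeMgBr (THF, 0 °C → rt) gives 1-(4,5-dichloro-1H-pyrrol-2-yl)ethan-1-one F6. Claisen condensation of its N,C-dianion with ethyl acetate (NaH, THF, reflux) gives 1-(4,5-dichloro-1H-pyrrol-2-yl)butane-1,3-dione F7. The trianion of F7 (LDA, 3.2 equiv, THF, 0 °C) is alkylated at its terminal carbon with bromide 2 to give 8.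

Further compounds
F1 | step 5 | 1,3-dimethoxy-2-(4-methylpentyl)benzene | COc1cccc(OC)c1CCCC(C)C
F2 | step 5 | (4,5-dichloro-1H-pyrrol-2-yl)[2,4-dimethoxy-3-(4-methylpentyl)phenyl]methanone | COc1ccc(C(=O)c2cc(Cl)c(Cl)[nH]2)c(OC)c1CCCC(C)C
F3 | step 4 | 3,3-dimethoxypropanal | COC(CC=O)OC
F4 | step 4 | 1-(4,5-dichloro-1H-pyrrol-2-yl)-5-hydroxy-7,7-dimethoxy-4-(4-methylpentyl)heptane-1,3-dione | COC(OC)CC(O)C(CCCC(C)C)C(=O)CC(=O)c1cc(Cl)c(Cl)[nH]1
F5 | step 2 | 4,5-dichloro-N-methoxy-N-methyl-1H-pyrrole-2-carboxamide | CON(C)C(=O)c1cc(Cl)c(Cl)[nH]1
F6 | step 2 | 1-(4,5-dichloro-1H-pyrrol-2-yl)ethan-1-one | CC(=O)c1cc(Cl)c(Cl)[nH]1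
F7 | step 2 | 1-(4,5-dichloro-1H-pyrrol-2-yl)butane-1,3-dione | CC(=O)CC(=O)c1cc(Cl)c(Cl)[nH]1
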